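The readings were generated by integration for substances that don't exist; scatter was added.

At early times substrate leaves faster than target appears: at 2.50 min Thursday's flask shows target for 45.0% of the substrate lost, and at 8.00 min Saturday's flask for 31.3%, the remainder unread.

| flask | substrate | remark | time |
|---|---|---|---|
| Thursday's | 0.20 M | run made earlier |  |
| Saturday's | 2.9 M | run made earlier |  |
| birch | 0.15 M |  | 1.0 h |
| larch | 2.0 M |  | 1.0 h |
| oak | 0.80 M |  | 1.0 h |
| cedar | 0.50 M |  | 1.0 h |
| ash | 0.30 M |  | 1.0 h |

| run | time / min | target / % | substrate / % |
|---|---|---|---|
| Thursday's | 2.50 | 13.1 | 70.9 |
| Thursday's | 6.00 | 24.3 | 45.1 |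
| Thursday's | 12.0 | 40.0 | 21.7 |
| Thursday's | 30.0 | 59.0 | 2.2 |
| Saturday's | 8.00 | 22.2 | 29.1 |
| Saturday's | 15.0 | 29.0 | 9.7 |
| Saturday's | 25.0 | 37.9 | 2.1 |
| Saturday's | 30.0 | 40.3 | 1.0 |

(scatter of a reading: 0.5 percentage points)

* ranking by amount of target, in percent of the substrate charged, from high to low, at 1.0 h (birch / larch / oak / cedar / ash)
* the amount of target, in percent of the substrate charged of the flask you put first, at 1.0 h
* the amount of target, in percent of the substrate charged of the flask you put last, at 1.0 h

- in a conversion other conformer counts as not yet reacted

Birch looks nearly like Thursday's flask, 0.15 M against 0.20 M, but Thursday's last reading, 59.0% at 30.0 min, is no end value, since 2.2% substrate still stands. Substrate in Thursday's flask reads a half-life of 5.45 min, far shorter than the 1.0 h asked, so this reckoning treats 1.0 h as an end.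

Saturday's last interval gives target gained per point of substrate lost, 2.18, a rough reading given the scatter of 0.5 percentage points. With that ratio taken for both flasks, the reckoned ends are 63.8% for Thursday's flask and 42.5% for Saturday's, lower with the larger charge.

This reckoning assumes a higher-order loss competing with first-order routes, and so writes end target as a dilute value divided by one plus charged c(substrate) over a charge scale. That scale is the charged c(substrate) at which end target stands at half its dilute value, here 5.18 M, and the two reckoned ends put the dilute value at 66.3%. Birch is reckoned at 64.4%, near Thursday's end because both charges are far below the scale, and larch at 47.8%, with ash, cedar and oak between in order of charge.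

The forecast, holding that the conformer “then slowly converts to target”, gives birch > ash > cedar > oak > larch, with 75.5% and 60%, the same order as this reckoning but higher values.

The simulation gives birch > ash > cedar > oak > larch, with 65.7% and 47.5%.

    substrate ⇌ other conformer (K = 2.40, k = 0.0710 min⁻¹)
    substrate → target (k = 0.0640 min⁻¹)
    other conformer → isomer of the product (k = 0.150 min⁻¹)
    target ⇌ isomer of the product (K = 0.460, k = 0.0580 min⁻¹)
    substrate + target → side product (k = 0.0610 M⁻¹ min⁻¹)

The scale 5.18 M gave larch 47.8% against 47.5%, and gives the neighbour of birch charged with 0.037 M 65.8% against its simulated 67.6%. In birch, the passing of substrate into other conformer and into target reached the midpoints of their turnover up to 1.0 h at 0.0794 h and 0.0941 h, while the step between target and isomer of the product had by itself a relaxation half-life of 0.0628 h, short against 1.0 h. In larch, substrate and target formed side product while both stood, and side product, each counted as two, reached 30.5% at 1.00 h.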